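The product I wanted was E, the D built into chains, counted per chain begun at the end of spring and of summer, two flasks that differ in J, 0.39 mM against 0.10 mM.

the same everywhere: Z 1.2 mM

|  | D | G | J | remark | time |
|---|---|---|---|---|---|
| west | 0.075 M | 0.015 M | 0.39 mM | run made earlier |  |
| north-east | 0.050 M | 0.030 M | 0.39 mM | run made earlier |  |
| spring | 0.050 M | 0.0150 M | 0.39 mM |  | 50 min |
| summer | 0.050 M | 0.0150 M | 0.10 mM |  | 50 min |

| run | time / min | E / % | D / % |
|---|---|---|---|
| west | 4.00 | 13.1 | 72.6 |
| west | 8.00 | 21.0 | 61.2 |
| west | 12.0 | 27.3 | 53.0 |
| west | 20.0 | 34.8 | 45.0 |
| north-east | 4.00 | 6.2 | 60.8 |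
| north-east | 8.00 | 6.8 | 48.5 |
| north-east | 12.0 | 5.1 | 44.4 |
| north-east | 20.0 | 0.6 | 43.0 |

(each reading ± 0.3 percentage points)

- which of the two ends with the longer chains by the average number of monomer units in a chain (chains begun, living or dead) ("neither" if they lie within 10 %) (spring / summer / neither)
- average number of monomer units in a chain (chains begun, living or dead) at the end, spring
- average number of monomer units in a chain (chains begun, living or dead) at the end, summer

- the average divides the monomer in chains by the number of chains begun, living and dead together
- the numbers in the tables scatter with a standard deviation of 0.3 percentage points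
- what may be going on: Z + J -> L; D + Q -> E + Q; E + Q -> D + Q; G + D -> X; D + Z -> Q + E
- the earlier runs do not show the number of chains; that part of a forecast is a guess

First, where does free D stop? A living end Q can add D to E and also give D back, so I looked for the level of free D at which the two balance. West and north-east were charged with the same Z and J, so I took them to hold equally many ends. Between 12.0 min and 20.0 min, west gained 0.703 mM min⁻¹ of E at free D 0.0367 M, while north-east lost 0.281 mM min⁻¹ at 0.0219 M. A straight line through these two points crosses zero at 0.0261 M, and I took this reading as the balance level of free D, the equilibrium monomer concentration, which is 52.2 % of the charge in spring and summer. Its slope gives a time constant of 15.1 min for those two runs, so in spring, charged with the same Z and J, 50 min is 3.31 time constants and hardly any of the starting gap should remain.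

Second, what else takes D? In west, the part that was neither E nor D reached 20.2 % at the last reading, against G charged at 20.0 %, so I counted one D lost to X per G. That is 30.0 % of the charge here, and I reckoned that it leaves 17.8 % as E in both flasks, taking summer to reach the same level of free D.

Third, how many chains? This part is a guess: I let each J remove one Z, which leaves 1.62 % of the charge as chains in spring and 2.20 % in summer. The lengths are then 11.0 for spring and 8.08 for summer, so spring is longer by a factor of 1.36, past the margin.

The forecast, working from a “ceiling-type monomer level”, gave 10.5 for spring, against my 11.0, and 8 for summer, against my 8.08, with spring longer.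

The flask gave 11.5 in spring and 8.53 in summer.

    Z + J → L (k = 1200 M⁻¹ s⁻¹)
    D + Q → E + Q, rate k2*[Q]*[D] (k = 1.40 M⁻¹ s⁻¹)
    E + Q → D + Q, rate k3*[Q] as long as [E] is above zero (k = 0.0360 s⁻¹)
    G + D → X (k = 0.0880 M⁻¹ s⁻¹)
    D + Z → Q + E (k = 0.420 M⁻¹ s⁻¹)

In summer, the loss of G and D to X had half of its turnover up to 50.0 min behind it by 3.03 min, and free D stood at 51.2 % of the charge at 25.0 min. At 50.0 min it stood at 51.3 %, with E at 18.8 % and Q at 2.20 % of the charge. For a neighbour of summer charged with 0.085 M of D, the level 0.0261 M gives 39.9 units per chain. That neighbour ended at 39.9 units, with free D at 30.7 % of its charge.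

The earlier runs and the new flask were generated by integration for an exercise, and the scatter is random.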